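The vessel is closed, stirred and held at one temperature, and we have two runs to go on. The violet run is this very flask, followed for its first 80.0 s; the red run has the same charges with more enzyme.

| setting | violet | red | flask |
|---|---|---|---|
| starting material | 5 mM | 5 mM | 5.0 mM |
| second substrate | 3 mM | 3 mM | 3.00 mM |
| free enzyme | 0.50 µM | 0.75 µM | 0.50 µM |
| remark | the very flask that is asked about, followed so far | run made earlier |  |
| time |  |  | 6.0 min |

- violet (time / s: target / %, starting material / %): 20.0: 25.5, 74.4; 40.0: 46.4, 54.5; 50.0: 52.0, 48.3; 80.0: 58.4, 41.8
- red (time / min: target / %, starting material / %): 0.500: 49.4, 49.7; 1.33: 60.3, 40.1; 2.50: 60.3, 39.7; 4.00: 60.4, 40.1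

(readings scatter by 0.5 percentage points)

- the numbers in the tables scatter by 0.5 percentage points (one standard deviation)

* amount of target in percent of the starting material charged, at 20 s, 1.5 min and 6.0 min

We build the flask up one process at a time. First comes just the main step: one starting material and one second substrate give one target. The red readings allow this, since at 2.50 min target and starting material add up to 100%. A one-to-one step stops with the scarcer charge, here the second substrate, the limiting reagent. So we call the second substrate charged over the starting material charged, never above one whole charge, the ceiling: 60.0%. It comes from the charges, so the red plateau of 60.3% is a true check on it.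

Next we add the enzyme as the clock. Red has 1.50 times the enzyme of this flask, and its 49.4% at 0.500 min lies between the violet readings at 40.0 s and 50.0 s, the stretch that holds the scaled time 45.0 s. The course therefore seems to run on enzyme times time. That moves the ceiling not at all, but it tells how soon the flask gets there: red at 4.00 min stands for this flask at 6.00 min.

Last comes whatever else may go on. Red target moves from 60.3% at 1.33 min to 60.4% at 4.00 min, inside the scatter, so we subtract nothing for it.

We commit to 60.0% at 6.0 min, to the violet reading 25.5% at 20 s, and to a little under the ceiling at 1.5 min, violet having read 58.4% already at 80.0 s. The forecast says 25.5%, 59.1% and 60.2%, the last 0.2 percentage points above our ceiling, on the ground that “the plateau holds”.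

The flask gives 26.3%, 59.6% and 60.0%.

    second substrate + loaded enzyme ⇌ second complex (K = 890 L mol⁻¹, k = 3.80 × 10⁶ L mol⁻¹ s⁻¹)
    second complex → free enzyme + target (k = 220 s⁻¹)
    first complex ⇌ loaded enzyme + first product (K = 0.100 M, k = 2800 s⁻¹)
    starting material + free enzyme ⇌ first complex (K = 280 L mol⁻¹, k = 1.00 × 10⁷ L mol⁻¹ s⁻¹)

Half of the turnover of the step that releases target is behind this flask by 0.388 min, far earlier than the 6.0 min asked, and at 6.00 min this flask holds 0% of its second substrate unbound and 40% of its starting material, with target on the ceiling of 60.0%. For a flask with half the starting material and the other amounts as they are, the ceiling comes to 100%, and that flask gives 100%.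

The numbers in the tables were generated by integration from invented constants; scatter was added.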